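At early times both earlier runs lose substrate faster than they gain product: at 2.50 min, Friday's run holds 26 % substrate and 3 % product. The substrate's loss therefore says little about yield, so read the product directly.

| setting | Friday's | Tuesday's | flask |
|---|---|---|---|
| substrate | 0.067 M | 0.15 M | 0.10 M |
| partner | 0.80 equiv | 0.80 equiv | 0.800 equiv |
| reagent | 1.5 equiv | 1.5 equiv | 1.50 equiv |
| protic impurity | 5 mM | 5 mM | 5.00 mM |
| remark | run made earlier | run made earlier |  |
| time |  |  | 10 min |

| run | time / min | product / % | substrate / % |
|---|---|---|---|
| Friday's | 2.50 | 3 | 26 |
| Friday's | 3.00 | 5 | 21 |
| Friday's | 5.00 | 7 | 15 |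
| Friday's | 6.00 | 11 | 12 |
| Friday's | 8.00 | 12 | 11 |
| Friday's | 12.0 | 14 | 12 |
| Tuesday's | 2.50 | 9 | 12 |
| Tuesday's | 3.00 | 12 | 5 |
| Tuesday's | 5.00 | 18 | 5 |
| Tuesday's | 6.00 | 21 | 4 |
| Tuesday's | 8.00 | 28 | 2 |
| Tuesday's | 12.0 | 33 | 4 |

(standard deviation of a reading: 1.5 percentage points)

- when, up to 10 min, the flask holds most product
- the amount of product, in percent of the substrate charged, at that time

- the analysis behind the earlier runs scatters by 1.5 percentage points, standard deviation

Fold concentration and time into one dimensionless number, a Damköhler number, with κ read from a run as product fraction per molar per minute: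

N = κ × substrate concentration × time

At 8.00 min, Friday's run gives κ = 0.224 /M/min and Tuesday's run 0.233 /M/min. These agree within the scatter, so at these equivalents of partner and reagent the substrate concentration folds in properly. A first round for this flask gives N = 0.233.

One number is not enough, though. At 12.0 min, Tuesday's κ is down to 0.183 /M/min, so the first answer probably runs high. Going round again, I take κ midway between those readings:

κ = 0.208 /M/min, N = 0.208

This yield number, the fraction of charged substrate expected as product, gives my 20.8 %. Tuesday's product still rises from 28 % to 33 % against a scatter of 1.5 percentage points, so I put the best time at 10 min.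

The forecast says 20 % at 10 min, a little below my figure, holding that “Percent yield scales about linearly with concentration”.

The flask gives 22.0 % at 10.0 min, against N = 0.208.

    substrate + reagent → open intermediate (k = 11.0 /M/min)
    reagent + partner → second intermediate (k = 1.90 /M/min)
    open intermediate + second intermediate → product (k = 2.20 /M/min)
    reagent + protic impurity → quenched reagent (k = 15.0 /M/min)
    reagent ⇌ dormant form (K = 11.0, k = 0.0550 /min)

At that time the flask's open intermediate stands at 72.4 %. Both earlier runs held partner at the same equivalents, so κ could belong to the partner's concentration as well as the substrate's. Taken that way, the neighbour flask charged with 0.320 equiv of partner, its other charges and time held, has its number scaled to 8.33 %; that flask gives 10.9 %.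

All runs come from a simulation from invented constants, noise included.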